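**Retrosynthetic overview**

1. Ring C is closed last. The C2–O1 bond is cut to give the open, fully unprotected 2',4',6'-trihydroxy-3',5'-diprenylchalcone; a chiral bifunctional organocatalyst plays the part of chalcone isomerase and sets (2S) in the final step. Ring A is symmetric, so either ortho OH gives the same flavanone.
2. The chalcone comes from a protecting-group-free Claisen–Schmidt condensation of 3,5-diprenylphloroacetophenone with 7-hydroxy-2,2-dimethyl-2H-chromene-6-carbaldehyde.
3. The dimethylpyran ring is made first, by oxidative cyclisation of 2,4-dihydroxy-5-prenylbenzaldehyde (hydride abstraction, o-quinone methide, oxa-6π electrocyclisation).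
4. All three prenyl groups are put on by direct aromatic C-prenylation of phloroacetophenone and 2,4-dihydroxybenzaldehyde.
5. Ring order: rings A and B are bought; the pyran ring is formed in step 3 and ring C in step 5.

The thiourea pseudoenantiomer that gives the (2S) sense is the one used (the target SMILES is the 2S flavanone; 2S shows a positive Cotton effect near 330 nm and a negative one near 290 nm); the sense is checked from the CD spectrum.

**Step 1**
Reactants: 1 2,4,6-trihydroxyacetophenone; 2 prenyl bromide (1-bromo-3-methylbut-2-ene, 2.1 equiv)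
Product: 4 3,5-diprenyl-2,4,6-trihydroxyacetophenone (1-[2,4,6-trihydroxy-3,5-bis(3-methylbut-2-enyl)phenyl]ethanone), via 3-prenylphloroacetophenone 3 (not isolated)
Conditions: 10% aq KOH, 0 °C → rt, 3 h; acidify, chromatography
Reagents that add atoms: none
Why: Aromatic C-prenylation of the phloroglucinol polyanion (Friedel–Crafts-type C-alkylation of an ambident phenoxide in water), which can only occur at the two free ring carbons, gives the symmetric diprenyl ketone after separation from mono- and over-alkylated material; no stereocentre is formed.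

**Step 2**
Reactants: 5 2,4-dihydroxybenzaldehyde; 6 2-methylbut-3-en-2-ol (1.3 equiv)
Product: 7 2,4-dihydroxy-5-prenylbenzaldehyde (2,4-dihydroxy-5-(3-methylbut-2-enyl)benzaldehyde)
Conditions: BF3·OEt2 (0.5 equiv), 1,4-dioxane, rt, 16 h; stopped at partial conversion, chromatography (5 recovered)
Reagents that add atoms: none
Why: Friedel–Crafts prenylation by the dimethylallyl cation (from the tertiary allylic alcohol and BF3) favours C5, which is para to the 2-OH, ortho to the 4-OH and less hindered than C3; the 3-prenyl isomer is the separable by-product and no stereocentre is formed.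

**Step 3**
Reactants: 7 2,4-dihydroxy-5-prenylbenzaldehyde
Product: 9 7-hydroxy-2,2-dimethyl-2H-chromene-6-carbaldehyde, via ortho-quinone methide 8 (not isolated)
Conditions: DDQ (1.1 equiv), toluene, 80 °C, 2 h
Reagents that add atoms: none
Why: DDQ oxidative cyclisation of an o-prenylphenol: benzylic hydride abstraction gives the o-quinone methide, which closes by oxa-6π electrocyclisation; only the 4-OH is ortho to the prenyl group, so only the linear chromene can form, and no stereocentre is created.

**Step 4**
Reactants: 4 3,5-diprenyl-2,4,6-trihydroxyacetophenone; 9 7-hydroxy-2,2-dimethyl-2H-chromene-6-carbaldehyde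
Product: 11 (E)-3-(7-hydroxy-2,2-dimethyl-2H-chromen-6-yl)-1-[2,4,6-trihydroxy-3,5-bis(3-methylbut-2-enyl)phenyl]prop-2-en-1-one (open chalcone), via aldol adduct 10 (not isolated)
Conditions: LiN(SiMe3)2 (6.5 equiv), THF, −78 °C → rt, 16 h, dark; AcOH quench at 0 °C, rapid chromatography
Reagents that add atoms: none
Why: Claisen–Schmidt (aldol) condensation through the polylithiated ketone: excess amide base removes all phenolic protons and the methyl ketone proton, the lithium enolate adds to the lithium-chelated salicylaldehyde (which stays electrophilic, as in alkaline condensations of free salicylaldehydes), and E1cB loss of hydroxide gives the E-enone; the strongly basic medium holds the product as the open chalcone polyphenoxide.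

**Step 5**
Reactants: 11 open chalcone
Product: 12 euchrenone a3, (2S)-5,7-dihydroxy-2-(7-hydroxy-2,2-dimethyl-2H-chromen-6-yl)-6,8-bis(3-methylbut-2-enyl)chroman-4-one
Conditions: 1-[3,5-bis(trifluoromethyl)phenyl]-3-(6'-methoxycinchonan-9-yl)thiourea (20 mol %; the 9-epi thiourea from quinine or quinidine, whichever leads to the 2S flavanone), toluene, 0 °C, dark, 24–72 h (chiral HPLC monitoring); filtration through silica with 0.5% AcOH in the eluent; recrystallisation to raise ee
Reagents that add atoms: none
Why: Proposed new method: enantioselective 6-endo-trig intramolecular oxa-Michael addition of the chalcone-isomerase type, in which the quinuclidine nitrogen acts as general base for one of the two equivalent ortho OH groups of ring A while the thiourea N–H pair binds the enone carbonyl already polarised by the hydrogen bond from the other ortho OH, so the phenoxide is delivered to one face of the β-carbon inside a chiral ion pair and C2 is set as (S) under catalyst control; the closest known reactions are the cinchona-thiourea-catalysed cyclisation of ester-activated 2'-hydroxychalcones to flavanones and the cinchona-alkaloid-catalysed cyclisation of 2',6'-dihydroxychalcones, and the low temperature, non-polar solvent and acidic silica quench keep the uncatalysed racemic closure and retro-Michael racemisation slow.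

**Compound list**

1 | 2,4,6-trihydroxyacetophenone (phloroacetophenone) | CC(=O)c1c(O)cc(O)cc1O | starting material
2 | prenyl bromide (1-bromo-3-methylbut-2-ene) | CC(C)=CCBr | starting material
3 | 3-prenylphloroacetophenone (1-[2,4,6-trihydroxy-3-(3-methylbut-2-enyl)phenyl]ethanone), not isolated | CC(=O)c1c(O)cc(O)c(CC=C(C)C)c1O | intermediate
4 | 3,5-diprenyl-2,4,6-trihydroxyacetophenone | CC(=O)c1c(O)c(CC=C(C)C)c(O)c(CC=C(C)C)c1O | intermediate
5 | 2,4-dihydroxybenzaldehyde | O=Cc1ccc(O)cc1O | starting material
6 | 2-methylbut-3-en-2-ol | CC(C)(O)C=C | starting material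
7 | 2,4-dihydroxy-5-prenylbenzaldehyde | O=Cc1cc(CC=C(C)C)c(O)cc1O | intermediate
8 | ortho-quinone methide (2-hydroxy-5-(3-methylbut-2-enylidene)-4-oxocyclohexa-2,6-diene-1-carbaldehyde skeleton; exocyclic alkene geometry undefined), not isolated | O=CC1=CC(=CC=C(C)C)C(=O)C=C1O | intermediate
9 | 7-hydroxy-2,2-dimethyl-2H-chromene-6-carbaldehyde | O=Cc1cc2C=CC(C)(C)Oc2cc1O | intermediate
10 | aldol adduct, racemic 3-hydroxy-3-(7-hydroxy-2,2-dimethyl-2H-chromen-6-yl)-1-[2,4,6-trihydroxy-3,5-bis(3-methylbut-2-enyl)phenyl]propan-1-one (present as its lithium salt), not isolated | CC(C)=CCc1c(O)c(CC=C(C)C)c(O)c(C(=O)CC(O)c2cc3C=CC(C)(C)Oc3cc2O)c1O | intermediate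
11 | (E)-3-(7-hydroxy-2,2-dimethyl-2H-chromen-6-yl)-1-[2,4,6-trihydroxy-3,5-bis(3-methylbut-2-enyl)phenyl]prop-2-en-1-one (open chalcone) | CC(C)=CCc1c(O)c(CC=C(C)C)c(O)c(C(=O)/C=C/c2cc3C=CC(C)(C)Oc3cc2O)c1O | intermediate
12 | euchrenone a3, (2S) | CC(C)=CCc1c(O)c(CC=C(C)C)c2c(c1O)C(=O)C[C@@H](c1cc3c(cc1O)OC(C)(C)C=C3)O2 | target

**Count and risks**

Total steps: 5. Longest linear sequence: 4 steps (5 → 7 → 9 → 11 → 12); step 1 is the convergent branch.

Most likely to fail:

Step 5 (enantioselectivity on an unactivated, electron-rich chalcone, and erosion of ee through reversible ring opening). The fallback sets out from 11 and comes back at 12. Chalcone 11 is closed under thermodynamic control (NaOAc, EtOH, reflux) to racemic euchrenone a3 F1. The enantiomers are then separated by preparative chiral-phase chromatography on amylose tris(3,5-dimethylphenylcarbamate), which gives 12 and (2R)-euchrenone a3 F2. F2 is re-racemised with NaOAc through the chalcone and resolved again.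

Step 4 (aldol of a tetra-anionic ketone with a phenoxide-bearing aldehyde). The fallback sets out from 4 and 9 and comes back at 11. MOMCl/i-Pr2NEt in CH2Cl2 converts 4 into 2-hydroxy-4,6-bis(methoxymethoxy)-3,5-diprenylacetophenone F3 (chelated OH left free) and 9 into 7-(methoxymethoxy)-2,2-dimethyl-2H-chromene-6-carbaldehyde F4. A classical KOH/EtOH–H2O Claisen–Schmidt condensation at rt joins them to the tris-MOM chalcone F5. Brief treatment with 3 M HCl in MeOH at rt removes the three acetals to give 11.

Step 2 (C5 versus C3 prenylation and acid-induced chroman formation). The fallback sets out from 5 and comes back at 7, and replaces Friedel–Crafts regiocontrol by a halogen-defined cross-coupling. ICl in AcOH gives 2,4-dihydroxy-5-iodobenzaldehyde F6, crystallised free of the 3-iodo isomer. Stille coupling with tributyl(3-methylbut-2-enyl)stannane (Pd(PPh3)4, DMF, 90 °C) then puts the linear prenyl group on the pre-defined carbon to give 7.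

**Further compounds**

F1 | step 5 | racemic euchrenone a3 (2RS) | CC(C)=CCc1c(O)c(CC=C(C)C)c2c(c1O)C(=O)CC(c1cc3c(cc1O)OC(C)(C)C=C3)O2
F2 | step 5 | (2R)-euchrenone a3 | CC(C)=CCc1c(O)c(CC=C(C)C)c2c(c1O)C(=O)C[C@H](c1cc3c(cc1O)OC(C)(C)C=C3)O2
F3 | step 4 | 2-hydroxy-4,6-bis(methoxymethoxy)-3,5-diprenylacetophenone | CC(=O)c1c(O)c(CC=C(C)C)c(OCOC)c(CC=C(C)C)c1OCOC
F4 | step 4 | 7-(methoxymethoxy)-2,2-dimethyl-2H-chromene-6-carbaldehyde | COCOc1cc2OC(C)(C)C=Cc2cc1C=O
F5 | step 4 | (E)-1-[2-hydroxy-4,6-bis(methoxymethoxy)-3,5-bis(3-methylbut-2-enyl)phenyl]-3-[7-(methoxymethoxy)-2,2-dimethyl-2H-chromen-6-yl]prop-2-en-1-one | COCOc1cc2OC(C)(C)C=Cc2cc1/C=C/C(=O)c1c(O)c(CC=C(C)C)c(OCOC)c(CC=C(C)C)c1OCOC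
F6 | step 2 | 2,4-dihydroxy-5-iodobenzaldehyde | O=Cc1cc(I)c(O)cc1O
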